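Each Q that passes through Q + D -> X + E takes one D with it, whatever its X then becomes, and that D is gone as E; the second Q of a G takes no D. A fraction of the Q charge passing that first step therefore costs, as E, a fixed multiple of that fraction of the D charge, and any L holds further D on top. This D price, Q charge over D charge, is 3.08 for north, where D is the limiting reagent, and 0.769 for south-east.

| flask | Q | D | remark | time |
|---|---|---|---|---|
| alpha | 0.29 M | 0.39 M | run made earlier |  |
| eta | 0.54 M | 0.39 M | run made earlier |  |
| gamma | 1.1 M | 0.39 M | run made earlier |  |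
| south-east | 0.30 M | 0.390 M |  | 30 min |
| north | 1.2 M | 0.390 M |  | 30 min |

| run | time / min | J / % | Z / % | G / % |
|---|---|---|---|---|
| alpha | 2.50 | 2.9 | 0.1 | 0.2 |
| alpha | 5.00 | 4.2 | 0.3 | 0.7 |
| alpha | 8.00 | 4.3 | 2.4 | 1.4 |
| alpha | 15.0 | 7.7 | 6.4 | 0.3 |
| alpha | 30.0 | 8.9 | 15.8 | 0.4 |
| eta | 2.50 | 2.1 | 0.1 | 0 |
| eta | 5.00 | 4.0 | 0.8 | 0 |
| eta | 8.00 | 5.0 | 3.1 | 0.6 |
| eta | 15.0 | 7.2 | 7.0 | 1.3 |
| eta | 30.0 | 7.4 | 14.6 | 1.9 |
| gamma | 2.50 | 1.7 | 0.8 | 0 |
| gamma | 8.00 | 3.9 | 1.7 | 0.7 |
| gamma | 15.0 | 4.7 | 5.0 | 0.8 |
| gamma | 20.0 | 4.3 | 7.1 | 2.7 |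
| gamma | 30.0 | 4.3 | 11.0 | 3.6 |

(scatter of a reading: 0.5 percentage points)

- in percentages every species weighs as the Q in it: one G counts as two
- for J the L are counted in
- steps thought possible: Q + D -> X + E; X <-> J; X <-> Z; Q + X -> G; D + J <-> L

- which of the two ends with the higher share of J in all that became J or Z or G ("neither" if they lie within 2 percentage points) (south-east / north / neither)
- share of J in all that became J or Z or G, south-east
- share of J in all that became J or Z or G, north

Counting J, Z and G divided by two, because a G holds two Q but one turnover, my reckoning gives the D spent on what was read at 30.0 min: alpha 18.5%, eta 31.8%, gamma 48.2%. The read shares of J are 35.5%, 31.0% and 22.8%, so gamma's share is lower than alpha's. Giving north gamma's turnover at north's price and extending the eta-gamma line gives 20.6%, while south-east should stay near alpha.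

The forecast says 34.5% for south-east and 22% for north, a little above my north, and chooses south-east: “More Q sends X into G”.

The flask gives 36.1% for south-east and 19.6% for north, so south-east ends higher.

    Q + D → X + E (k = 0.0530 L mol⁻¹ min⁻¹)
    X ⇌ J (K = 0.330, k = 3.10 min⁻¹)
    X ⇌ Z (K = 3.10, k = 0.0750 min⁻¹)
    Q + X → G (k = 0.00990 L mol⁻¹ min⁻¹)
    D + J ⇌ L, settled at all times (K = 4.40 L mol⁻¹)

Charged with south-east's Q, north's share rises from 19.6% to 36.1%, level with south-east, and that change would undo the forecast's choice. The depletion of D is a part of north's low share: with D held, north reaches 38.1%. In north, the price times J, Z, G divided by two, the unread X and L leaves 21.0% of D, and the flask holds 21.0%. In the neighbour charged with 0.72 M of Q, the same count leaves 38.2%, and that flask holds 38% of D with a share of 26.9%.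

(The readings were computed with constants of no real substance.)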